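If a charge of E turns into Z under dosed X while Z also reacts with E to give J, I carry one number for the final split.

| setting | Sunday's | flask |
|---|---|---|
| E | 0.050 M | 0.050 M |
| X | 1.2 mM (in portions, 4) | 1.2 mM (in portions, 4) |
| remark | the very flask that is asked about, followed so far; portions every 4.0 min | the portions of X follow each other after 4.0 min, the first at the start |
| time |  | 12 h |

Sunday's run (percent of the E charged)

| time / min | Z / % | J / % | E / % |
|---|---|---|---|
| 5.00 | 0.2 | 0 | 97.5 |
| 10.0 | 1.9 | 1.8 | 96.3 |
| 25.0 | 9.9 | 0.2 | 89.1 |
| 60.0 | 24.0 | 5.4 | 67.9 |

(standard deviation of a reading: 1 percentage point)

1. which holds at 12 h: what has brought the reaction to rest, or that it has not come to rest (forward and back rates have come level / all of E has reacted / it is still moving / no working catalyst is left)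
2. amount of Z at 12 h, in percent of the E charged
3. amount of J at 12 h, in percent of the E charged

- a species is counted by the E in it: one J counts as two
- the reaction counts as stopped when no species that holds the E changes by six tenths of a point or more over the second half of the time

I take the fraction of E turned as my clock and let Z rise steadily along it. J then grows with the product of E and Z, which integrates in closed form. Early on, J equals a constant times Z squared, and when E is gone, J is a third of that constant. The readings at 60.0 min give 0.938: this is my side number, early J over Z squared, a selectivity factor of sorts. It remains a reading, with 1 percentage point of scatter on J.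

At Sunday's average fall between 5.00 min and 60.0 min, the E remaining at 60.0 min lasts 2.10 h, less than the 12 h asked. So I expect E to run out, with J near 31.3% and Z near 68.7%.

The forecast says all of E has reacted, with Z 60% and J 38%, so its J stands above mine. Its ground: “J appears late, roughly as time squared”.

The flask gives all of E has reacted, with Z 67.9% and J 32.1%. By 6.00 h it already held Z 67.8%, J 32.0% and E 0.155%. A third of the side number lies 0.80 points below the J of this flask at 12 h.

    E + X ⇌ Q (K = 290 L mol⁻¹, k = 27.0 L mol⁻¹ min⁻¹)
    Q → L (k = 0.280 min⁻¹)
    L → X + Z (k = 32.0 min⁻¹)
    E + L → D (k = 0.210 L mol⁻¹ min⁻¹)
    E + Z → J (k = 0.120 L mol⁻¹ min⁻¹)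

With 0.20 M of E and the same X, I scale the side number by the square of the E charge, which gives 15.0. A third of that exceeds the whole charge, so the rule of a third, which neglects the Z that J consumes, does not hold here, and I keep only a size for Z in this neighbour: one over the root of the side number, 25.8%, the scale at which the side rate matches the main rate with E and Z alike. That neighbour gives Z 22.5% and J 77.4%.

The earlier runs and the new flask come from a simulation from invented constants, noise included.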